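## Structural features

The target is a caged tetracycle: a bicyclo[3.3.1]nonane-2,4,9-trione (C1–C9) whose C3 and C7 are joined a second time through the two-carbon bridge C11–C10, which makes a homoadamantane, with a cyclopentane (C3, C11, C12, C13, C14) fused on the C3–C11 bond. C1 carries the benzoyl group, C5 the (E)-geranyl chain, C8 and C12 are gem-dimethyl carbons and C13 bears the isopropenyl group. Of the six stereocentres, C1, C5 and C7 are bridgeheads that the cage fixes once C3 and C11 are set. The independent elements are therefore the cis relation of the C4 and C10 arms on the adjacent carbons C3 and C11, the trans relation of C11 and C13 across C12, and the absolute configuration. Fragile are the triacylated carbon C1 and the non-enolisable 1,3-dicarbonyl arrays at C3 and C5 (retro-Claisen cleavage by nucleophiles), and the geranyl diene and the isopropenyl group (acid, radicals). The real difficulty is crowding: five quaternary carbons (C1, C3, C5, C8, C12), the vicinal pair C1–C8 among them, sit in or on a rigid cage in which no ketone can be enolised to correct an error. The key step exploits the ring C5–C6–C7–C8–C1–C9: a cyclohexanone with its carbonyl at C9 is the retron of a [4+2] cycloaddition between the 2-oxygenated diene C6=C5–C9(O)=C1 and the alkene C7=C8, and because C5 and C7 are also joined through C4–C3–C11–C10, the cycloaddition can be intramolecular and close the six- and the seven-membered ring together. C10, a methylene group in the target, carries a carbonyl group for this step so that C7=C8 is an enone, and the C5=C9 enol ether left by the cycloaddition marks C5 and masks C9 for the steps that follow.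

## Logic of the disconnections

31 ⇒ 30. The C1–benzoyl bond is cut first. C1 of 30 holds the only acidic hydrogen of the cage (between C2=O and C9=O), and the most cleavage-prone unit is thereby added last. The forward step must deprotonate a bridgehead with a base that neither adds to nor reduces the ketones and must acylate on carbon.

30 ⇒ 29. The C1–C2 bond is cut (retro-Claisen). This opens the trione ring and the second seven-membered ring of the cage and leaves a bicyclo[4.3.1]decanedione with the ester C2 on C3 and a methylene group at C1. The forward step needs the C9 enolate to form only at C1 (C5 is quaternary) and needs a driving force, because the product has no ordinary acidic hydrogen.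

29 ⇒ 27 + 28. The bond from C5 to the geranyl chain is cut; C5 of 27 lies between two carbonyls. This removes ten carbons and the (E)-alkene from all earlier steps. The forward step must alkylate on carbon at a hindered bridgehead, at the unsubstituted allyl terminus and with retention of the (E)-geometry.

27 ⇒ 26 ⇒ 25. No carbon–carbon bond is cut: the C4 ketone goes back to a silyl-protected alcohol and the C9 ketone to the C5=C9 silyl enol ether. In 25 the ester is the only carbonyl group. The forward steps must remove both silyl groups without retro-aldol cleavage of 26.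

25 ⇒ 24 ⇒ 23 ⇒ 22. The C10 methylene group is traced back to the ketone that activated the dienophile. The oxygen is removed directly after the cycloaddition, while C9 is an enol ether and C4 a silyl ether, so that hydride meets one ketone only. Left to the end, the same operation would have to distinguish C10 from four other ketones and tolerate the geranyl diene. The forward steps need a radical at C10 that finds no alkene within reach.

22 ⇒ 21. C6–C7 and C1–C8 are cut (retro-[4+2]). Two rings, two skeletal bonds, the quaternary C8 and the stereocentre C7 disappear, leaving a monocyclic cyclopentane with a diene arm on C3 and an enone arm on C11. The forward step needs a hindered β,β-dimethyl enone to act as dienophile and needs the enol ether to survive.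

21 ⇒ 20 ⇒ 19 ⇒ 18 ⇒ 15 + 16. First the O–Si bond of the enol ether and the C9 carbonyl (back to its dioxolane), then the C10 carbonyl (back to the carbinol), then the C10–C7 bond are cut. The diene is made last so that it never meets an oxidant or an organometallic reagent. This demands an enolisation that selects the methyl ketone over the enone, and a ketal that keeps C9 silent while 17 adds to the aldehyde.

15 ⇒ 14 ⇒ 13 ⇒ 11 + 4. The C4–C5 bond is cut: the C5–C9–C1 unit arrives as the α-metalated, ketal-protected form of 1 (12, from 4), and C4 is the masked aldehyde of 11. An organolithium is chosen because an amine-catalysed Baylis–Hillman coupling of 1 is too slow for a quaternary, lactol-masked aldehyde. The diol 13 is differentiated through the different reactivity of a primary and a hindered secondary triethylsilyl ether.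

11 ⇒ 10 ⇒ 9 ⇒ 8. The lactone C4–O bond is cut. Lactonisation of the C10 hydroxyl onto the only ester it can reach (the cis one) distinguishes the two esters of the malonate carbon. This creates the C3 stereocentre and labels the cis carbonyl as C4 and the other as C2. The enantiomers are separated here.

8 ⇒ 7 + 6. C3–C11 and C12–C13 are cut ([3+2] annulation). The whole cyclopentane with C11, C12 and C13 comes from two prenyl units. The forward step must add a malonyl radical to the CH end of 6, close 5-exo before the tertiary radical is oxidised, and place C11 and C13 trans.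

7 ⇒ 5 + 6 and 4 ⇒ 3 ⇒ 2 ⇒ 1. The C3–C14 bond is an allylic alkylation of 5 by 6. The bromovinyl ketal 4 comes from 1 by bromination, ketalisation and dehydrobromination.

## Other disconnections considered

Alternative 1: The cut is C3–C11 and C3–C12, leading back to the diazo dione A1, a bicyclo[3.3.1]nonane-2,4,9-trione with benzoyl at C1, geranyl at C5, a diazo group at C3 and an endo prenyl group on C7 whose alkene carbons are C11 and C12. In the forward direction Rh2(OAc)4 would generate an electrophilic carbenoid at C3 that adds to C11=C12 and gives the cyclopropane-fused cage A2.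
- In its favour: it starts from an intact trione core at the final oxidation level. It needs no oxygen at C10 that must later be removed and no protecting group at C4. On redox and protecting-group economy it is better than the chosen plan. Diazo transfer to a 2-unsubstituted 1,3-dione and cyclopropanation of trisubstituted alkenes by diacyl carbenoids are well-established reaction types, so the ring closure itself stands on precedent at least equal to that of the chosen cycloaddition.
- Against it here: the geranyl alkene nearest C5 can reach the C3 carbenoid through a five-membered arrangement and should compete with the C7 prenyl group, which must also sit axial. A2 still lacks C13, C14 and the isopropenyl group. These would have to be inserted by opening the C3–C12 bond of the acceptor cyclopropane. A polar opening puts the cation at C12, which would bond to the unsubstituted end of an isoprene-type partner, so the isopropenyl carbon would end up next to C3 instead of C12, and C13 would be set without a controlling element.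
- Comparison: the chosen plan fixes the cyclopentane and its C11/C13 relation before any cage exists and uses them to set C7. Alternative 1 makes the cage first and leaves the cyclopentane to a late annulation of uncertain regiochemistry. It might be shorter in steps if that annulation could be solved, but it has two uncertain events (chemoselective cyclopropanation, regioselective ring expansion) against one in the chosen plan.

Alternative 2: The cut is C4–C5 and C1–C2, the two acyl–carbon bonds of the trione ring, leading back to A3. In A3 the methyl enol ether of the 2-geranyl-5,5-dimethylcyclohexanone is linked from C7 through C10 to C11 of an isopropenyl-dimethylcyclopentane-1,1-dicarbonyl dichloride. Two successive C-acylations of the enol ether (first at C5, then at C1) would give A4, which is the same compound as 30, so the last step would be shared with the chosen plan.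
- In its favour: acylation by an acid chloride is irreversible, which is better than the reversible ester condensation of step 21. The trione is reached at the right oxidation level without any oxygen at C10 or redox change at C4, which is also better. Its end point equals that of the chosen plan.
- Against it here: C7 in A3 is joined to the cyclopentane only through the flexible C10 methylene group, so its configuration relative to C11 and C13 must be set by a separate fragment coupling without internal control. The first acylation must build the quaternary C5 on a tetrasubstituted enol ether that already bears the geranyl chain, where O-acylation is the usual competitor. The two acid chloride groups are diastereotopic and only one pairing can close the cage. A bis(acid chloride) and the HCl it releases are a poor match for the isopropenyl group, the geranyl diene and the enol ether.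
- Comparison: structurally A3 is more convergent. Mechanistically its ring closure is sounder than the Claisen step, but its C5 bond formation is less secure than the allylation of 27. In step count it is probably similar once the two chiral fragments and their union are counted, and the stereochemical problem of C7 is left open where the chosen cycloaddition solves it.

Alternative 3: The cut is C10–C11 and C12–C13, leading back to A5, a bicyclo[3.3.1]nonanetrione carrying the benzoyl and geranyl groups, a formyl group (C10) on C7 and, on C3, both a 2-methylprop-1-enyl group (C11=C12) and a prenyl group (C14–C13=). A Lewis acid would activate the aldehyde, C11 would attack C10 (Prins closure of the seven-membered ring), the tertiary cation at C12 would be captured 5-exo by the prenyl alkene and proton loss would give the isopropenyl group of A6, the C10-hydroxy target. A final deoxygenation would follow.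
- In its favour: one step forms two rings, two carbon–carbon bonds and the stereocentres C11 and C13 from a substrate that already holds every carbon of the target. In bond-forming efficiency this is better than anything in the chosen plan, and no early resolution of a cyclopentane is needed.
- Against it here: A5 requires a quaternary C3 with a directly attached alkenyl group, which is hard to install on a hindered dione, and C3 must be set relative to the cage. The C12 cation can lose a proton or be trapped by a ketone oxygen before the second ring closes. The final elimination must go to the methyl side, and the C11/C13 relation rests on an unconstrained cyclisation geometry. The Lewis acid threatens the geranyl diene and the triacylated C1. The deoxygenation at C10 is needed in both plans, which makes them equal on that count. In alternative 3, however, it comes at the very end, beside five ketones and with a geranyl alkene within radical reach, whereas the chosen plan does it when one ketone and no geranyl chain are present.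
- Comparison: alternative 3 is the most step-economical on paper and the richest in complexity gain per step. The chosen plan forms the same bridge carbon by a pericyclic step whose regiochemistry and facial course are fixed by the tether, and pays for this control with more steps.

Key step: step 14

Assumption 1: compound 8 is racemic; the enantiomers are separated at lactone 10 by preparative chromatography on a chiral stationary phase and the (1R,5S,7S) enantiomer is carried on.

Assumption 2: the carbinol carbon C4 formed in step 7 is drawn (S) for definiteness; either epimer or the mixture serves, because C4 becomes a ketone in step 19.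

## Route

Step 1
Reactants: 1 methyl vinyl ketone (but-3-en-2-one)
Product: 3 2-(1,2-dibromoethyl)-2-methyl-1,3-dioxolane, via 3,4-dibromobutan-2-one 2 (not isolated)
Conditions: Br2, CH2Cl2, −15 °C; then HOCH2CH2OH, p-TsOH (cat.), benzene, reflux (Dean–Stark)
Reagents that add atoms: bromine, BrBr; ethylene glycol, OCCO
Why: Ionic addition of bromine to the enone followed by acid-catalysed ketalisation with azeotropic removal of water; the lachrymatory dibromo ketone is carried on without isolation.

Step 2
Reactants: 3 2-(1,2-dibromoethyl)-2-methyl-1,3-dioxolane
Product: 4 2-(1-bromoethenyl)-2-methyl-1,3-dioxolane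
Conditions: KOt-Bu, THF, 0 °C to rt
Reagents that add atoms: none
Why: E2 dehydrobromination removes the hydrogen on the carbon next to the ketal carbon, as in the standard preparation of 2-bromoacrolein acetals, and gives the 1-bromovinyl ketal, a masked C6=C5–C9(=O)–C1 unit.

Step 3
Reactants: 5 dimethyl malonate; 6 prenyl acetate (3-methylbut-2-en-1-yl acetate)
Product: 7 dimethyl 2-(3-methylbut-2-en-1-yl)malonate
Conditions: NaH, Pd(PPh3)4 (2 mol %), THF, 60 °C (5 in excess)
Reagents that add atoms: none
Why: Tsuji–Trost allylation; the malonate anion attacks the less hindered terminus of the dimethylallyl complex of palladium formed from zerovalent palladium and 6, which gives the linear prenyl product, and the excess of 5 suppresses double allylation.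

Step 4
Reactants: 7 dimethyl 2-(3-methylbut-2-en-1-yl)malonate; 6 prenyl acetate
Product: 8 dimethyl (2S*,4S*)-2-(acetoxymethyl)-3,3-dimethyl-4-(prop-1-en-2-yl)cyclopentane-1,1-dicarboxylate (racemic, acetoxymethyl and isopropenyl trans)
Conditions: Mn(OAc)3·2H2O (2.2 equiv), Cu(OAc)2·H2O (0.2 equiv), 6 (5 equiv), AcOH, 60 °C
Reagents that add atoms: none
Why: Oxidative radical [3+2] annulation: the malonyl radical formed by trivalent manganese adds to the CH end of 6 (C3–C11), the tertiary radical at C12 closes 5-exo onto the prenyl group (C12–C13), and divalent copper oxidises the new tertiary radical to the isopropenyl group. The chair-like transition state of the 5-exo closure places the acetoxymethyl group pseudo-equatorial, which should favour the trans relation of C11 and C13; the product is racemic.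

Step 5
Reactants: 8 dimethyl (2S*,4S*)-2-(acetoxymethyl)-3,3-dimethyl-4-(prop-1-en-2-yl)cyclopentane-1,1-dicarboxylate
Product: 10 methyl (1R,5S,7S)-6,6-dimethyl-2-oxo-7-(prop-1-en-2-yl)-3-oxabicyclo[3.3.0]octane-1-carboxylate, via hydroxy diester 9 (not isolated)
Conditions: K2CO3, MeOH, 0 °C to rt; AcOH work-up; preparative SFC on a chiral stationary phase (CO2/MeOH)
Reagents that add atoms: none
Why: Methanolysis of the acetate frees the C10 hydroxyl, which can lactonise only onto the ester cis to it (cis-fused five-membered lactone). This differentiates the two esters and fixes C3, with the lactone carbonyl as C4 and the remaining ester as C2; the enantiomers are then separated.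

Step 6
Reactants: 10 methyl (1R,5S,7S)-6,6-dimethyl-2-oxo-7-(prop-1-en-2-yl)-3-oxabicyclo[3.3.0]octane-1-carboxylate
Product: 11 lactol, methyl (5S,7S)-2-hydroxy-6,6-dimethyl-7-(prop-1-en-2-yl)-3-oxabicyclo[3.3.0]octane-1-carboxylate (ring fusion as in 10, mixture of anomers)
Conditions: i-Bu2AlH (1.1 equiv), CH2Cl2, −78 °C; aq. potassium sodium tartrate
Reagents that add atoms: none
Why: The γ-lactone carbonyl is more electrophilic than the neopentyl-type methyl ester and its tetrahedral aluminate is stable at −78 °C, so the reduction should stop at the lactol.

Step 7
Reactants: 11 lactol; 4 2-(1-bromoethenyl)-2-methyl-1,3-dioxolane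
Product: 13 diol, methyl 1-[(1S)-1-hydroxy-2-(2-methyl-1,3-dioxolan-2-yl)prop-2-en-1-yl]-2-(hydroxymethyl)-3,3-dimethyl-4-(prop-1-en-2-yl)cyclopentane-1-carboxylate (ring carbons as in 10), via 1-(2-methyl-1,3-dioxolan-2-yl)ethenyllithium 12 (not isolated)
Conditions: 4 (3 equiv), t-BuLi (6 equiv), THF, −78 °C; then 11, −78 to −20 °C; aq. NH4Cl
Reagents that add atoms: none
Why: Bromine–lithium exchange gives an α-ketovinyl anion equivalent; one equivalent opens the lactol to the aldehyde alkoxide and the next adds to the aldehyde, which is far more reactive than the hindered ester. The new carbinol centre C4 is not controlled and need not be.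

Step 8
Reactants: 13 diol
Product: 14 bis(triethylsilyl) ether of 13 (C4–OSiEt3 and C10–OSiEt3)
Conditions: Et3SiCl, imidazole, DMAP (cat.), DMF, rt to 40 °C
Reagents that add atoms: chlorotriethylsilane, CC[Si](CC)(CC)Cl
Why: Standard silylation of both hydroxyl groups; the chloride with imidazole avoids a Lewis acidic silyl triflate beside the ketal.

Step 9
Reactants: 14 bis(triethylsilyl) ether
Product: 15 aldehyde, methyl 2-formyl-3,3-dimethyl-1-[(1S)-2-(2-methyl-1,3-dioxolan-2-yl)-1-(triethylsilyloxy)prop-2-en-1-yl]-4-(prop-1-en-2-yl)cyclopentane-1-carboxylate (ring carbons as in 10)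
Conditions: (COCl)2, DMSO, CH2Cl2, −78 to −30 °C; then Et3N, −78 to 0 °C
Reagents that add atoms: none
Why: Under Swern conditions a primary triethylsilyl ether is cleaved and oxidised directly to the aldehyde while the hindered secondary triethylsilyl ether stays, which saves a separate deprotection. The low temperature guards C11 against epimerisation.

Step 10
Reactants: 15 aldehyde; 16 1-bromo-2-methylprop-1-ene
Product: 18 allylic alcohol (C10 carbinol of 15 bearing the 2-methylprop-1-enyl group; mixture of C10 epimers), via 2-methylprop-1-enylmagnesium bromide 17 (not isolated)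
Conditions: 16, Mg, THF, 40 °C; then 15, THF, −78 °C; aq. NH4Cl
Reagents that add atoms: none
Why: Grignard addition to the aldehyde at low temperature; the ketal masks the C9 carbonyl and the ester on the quaternary C3 is too hindered to compete. The carbinol configuration is irrelevant.

Step 11
Reactants: 18 allylic alcohol
Product: 19 enone ketal, methyl 3,3-dimethyl-2-(3-methylbut-2-enoyl)-1-[(1S)-2-(2-methyl-1,3-dioxolan-2-yl)-1-(triethylsilyloxy)prop-2-en-1-yl]-4-(prop-1-en-2-yl)cyclopentane-1-carboxylate
Conditions: Dess–Martin periodinane, NaHCO3, CH2Cl2, 0 °C to rt
Reagents that add atoms: none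
Why: Buffered Dess–Martin oxidation of the allylic alcohol gives the β,β-dimethyl enone without touching the ketal or the silyl ether.

Step 12
Reactants: 19 enone ketal
Product: 20 enone methyl ketone, methyl 3,3-dimethyl-2-(3-methylbut-2-enoyl)-1-[(1S)-2-methylidene-3-oxo-1-(triethylsilyloxy)butyl]-4-(prop-1-en-2-yl)cyclopentane-1-carboxylate
Conditions: pyridinium p-toluenesulfonate (cat.), acetone–H2O (10:1), 40 °C
Reagents that add atoms: water, O
Why: Mild acid hydrolysis of the allylic dioxolane unveils the α-methylene methyl ketone; the hindered secondary silyl ether and the enone should tolerate the weak acid.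

Step 13
Reactants: 20 enone methyl ketone
Product: 21 siloxydiene–enone, methyl 3,3-dimethyl-2-(3-methylbut-2-enoyl)-1-[(1S)-2-methylidene-1,3-bis(triethylsilyloxy)but-3-en-1-yl]-4-(prop-1-en-2-yl)cyclopentane-1-carboxylate (diene arm on C3 cis to the enone arm on C11, ester trans to it, isopropenyl trans to the enone arm)
Conditions: KN(SiMe3)2 (1.1 equiv), Et3SiCl (1.5 equiv), THF, −78 °C (base added to ketone and chlorosilane)
Reagents that add atoms: chlorotriethylsilane, CC[Si](CC)(CC)Cl
Why: Kinetic deprotonation with silylation in the same flask takes the unhindered methyl group of the α-methylene ketone in preference to the shielded tertiary C11–H and the γ-methyl groups of the enone, giving the 2-siloxydiene. Forming the diene last keeps it out of every oxidation and organometallic step.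

Step 14
Reactants: 21 siloxydiene–enone
Product: 22 bridged adduct: cyclopentane-fused bicyclo[4.3.1]dec-1(9)-ene with ring C5=C9(OSiEt3)–C1H2–C8Me2–C7H–C6H2, bridge C7–C10(=O)–C11H–C3(CO2Me)–C4H(OSiEt3)–C5 and cyclopentane C3–C11–C12Me2–C13H(isopropenyl)–C14H2; C7 as in the target
Conditions: Me2AlCl (1.2 equiv), CH2Cl2, −78 to −20 °C; Et3N, then aq. NaHCO3
Reagents that add atoms: none
Why: Me2AlCl binds the C10 carbonyl of the s-cis β,β-dimethyl enone, and the 2-siloxydiene, held at its inner carbon C5 through C4–C3–C11–C10, adds across C7=C8 in a concerted but asynchronous [4+2] in which the C1–C8 bond runs ahead of C6–C7. The closest known reaction type is the type 2 intramolecular Diels–Alder reaction of 2-substituted dienes with a four-atom tether, which gives bicyclo[4.3.1]decenes with a bridgehead double bond, together with Lewis-acid [4+2] additions of hindered 2-siloxydienes to β,β-disubstituted enones. The cyclohexene C5–C6–C7–C8–C1–C9 closes by the cycloaddition itself, and the cycloheptane C3–C4–C5–C6–C7–C10–C11 closes as the tether ring through the C6–C7 bond, exo with respect to the dienophile. The only new stereocentre, C7, is set by the cyclopentane: with the C4 and C10 arms cis on C3 and C11, the diene reaches the enone on the face that keeps C8 and its methyl groups away from the C12 gem-dimethyl group, so the C9–C1–C8 bridge forms on the ester side and H7 points outward. Regiochemistry needs no outside control, because the tether allows only the meta-bridged mode and this mode also pairs the nucleophilic diene terminus C1 with the electrophilic β-carbon C8. The step needs conjugate addition in preference to carbonyl addition and needs the enol ether to survive; the s-cis enone, the low temperature and the proton-scavenging alkylaluminium should secure both, and the C5=C9 double bond is allowed at the bridgehead because it lies trans in a nine-membered ring of the bicycle.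

Step 15
Reactants: 22 bridged adduct
Product: 23 C10 alcohol of 22 (mixture of C10 epimers)
Conditions: NaBH4, EtOH–THF (1:4), 0 °C to rt
Reagents that add atoms: none
Why: Borohydride reduces the only ketone; the ester is inert and the C9 carbonyl is masked as the bridgehead enol ether, which is why the oxygen at C10 is removed at this stage and not at the end. The carbinol configuration is irrelevant.

Step 16
Reactants: 23 C10 alcohol
Product: 24 C10 S-methyl xanthate of 23
Conditions: NaH, imidazole (cat.), THF, 0 °C; CS2; then MeI, rt
Reagents that add atoms: carbon disulfide, S=C=S; iodomethane, CI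
Why: Xanthate formation from the alkoxide, the first half of a Barton–McCombie deoxygenation; no other acidic or electrophilic site is exposed (the ester has no α-hydrogen).

Step 17
Reactants: 24 C10 xanthate
Product: 25 C10-deoxy adduct (22 with CH2 at C10; silyl enol ether, silyl ether and ester intact)
Conditions: Bu3SnH, AIBN (cat.), toluene, 90 °C
Reagents that add atoms: none
Why: Barton–McCombie deoxygenation; the secondary C10 radical has no productive cyclisation path (the isopropenyl group is trans on the cyclopentane and attack on the enol ether would need a four-membered ring), so hydrogen transfer from the stannane should give the methylene group.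

Step 18
Reactants: 25 C10-deoxy adduct
Product: 26 β-hydroxy ketone (C4–OH, C9=O, H at the bridgehead C5; ester on C3)
Conditions: HF·pyridine, pyridine, THF, 0 °C to rt
Reagents that add atoms: none
Why: Buffered fluoride-assisted desilylation removes both silyl groups; C-protonation of the enol ether at the bridgehead C5 can occur only from outside, and the mildly acidic medium avoids retro-aldol cleavage of the β-hydroxy ketone.

Step 19
Reactants: 26 β-hydroxy ketone
Product: 27 bridged 1,3-diketone (C4=O and C9=O flanking C5–H)
Conditions: Dess–Martin periodinane, NaHCO3, CH2Cl2, rt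
Reagents that add atoms: none
Why: Dess–Martin oxidation of the hindered secondary alcohol; the C4 stereocentre disappears and the only acidic hydrogen between two carbonyls is now at C5.

Step 20
Reactants: 27 bridged 1,3-diketone; 28 geranyl acetate
Product: 29 C5-geranyl diketo ester
Conditions: NaH, THF, 0 °C; then 28, Pd(PPh3)4 (5 mol %), THF, 50 °C
Reagents that add atoms: none
Why: Tsuji–Trost allylation of the sodium enolate of the 1,3-diketone: attack at the less hindered terminus of the geranyl complex of palladium gives the linear (E)-product, and any O-allylation is reversible under zerovalent palladium, so the C-allylated quaternary centre accumulates. C5 is a bridgehead, so the new chain can only point outward.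

Step 21
Reactants: 29 C5-geranyl diketo ester
Product: 30 des-benzoyl cage trione (C1–H)
Conditions: lithium 2,2,6,6-tetramethylpiperidide (3 equiv, from n-BuLi and the amine), THF, −78 to 0 °C; AcOH, −78 °C
Reagents that add atoms: none
Why: Intramolecular Claisen (Dieckmann-type) condensation: the only enolisable position is C1, whose enolate attacks the C2 ester held over it on C3 and closes the trione ring and the second seven-membered ring of the cage; C1 becomes a bridgehead, so its configuration is fixed by the ring. Excess hindered amide base should convert the product into its C1 anion, which protects it from cleavage by methoxide until the cold acidic quench.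

Step 22
Reactants: 30 des-benzoyl cage trione
Product: 31 target, CNP0110731.1
Conditions: lithium 2,2,6,6-tetramethylpiperidide (1.5 equiv, from n-BuLi and the amine), THF, −78 °C; PhCOCl, −78 to 0 °C
Reagents that add atoms: benzoyl chloride, O=C(Cl)c1ccccc1
Why: Bridgehead deprotonation between the C2 and C9 carbonyls followed by C-acylation, the reaction type used for bridgehead substitution of bicyclo[3.3.1]nonanetriones. The base has no β-hydrogen and cannot reduce the ketones, and C1–H is the only acidic hydrogen left.

## Compound list

1 | methyl vinyl ketone (but-3-en-2-one) | CC(=O)C=C | starting material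
2 | 3,4-dibromobutan-2-one (racemic, not isolated) | CC(=O)C(Br)CBr | intermediate
3 | 2-(1,2-dibromoethyl)-2-methyl-1,3-dioxolane (racemic) | CC1(OCCO1)C(Br)CBr | intermediate
4 | 2-(1-bromoethenyl)-2-methyl-1,3-dioxolane | C=C(Br)C1(C)OCCO1 | intermediate
5 | dimethyl malonate | COC(=O)CC(=O)OC | starting material
6 | prenyl acetate (3-methylbut-2-en-1-yl acetate) | CC(C)=CCOC(C)=O | starting material
7 | dimethyl 2-(3-methylbut-2-en-1-yl)malonate | COC(=O)C(CC=C(C)C)C(=O)OC | intermediate
8 | dimethyl (2S*,4S*)-2-(acetoxymethyl)-3,3-dimethyl-4-(prop-1-en-2-yl)cyclopentane-1,1-dicarboxylate (racemic; one enantiomer drawn) | C=C(C)[C@@H]1CC(C(=O)OC)(C(=O)OC)[C@@H](COC(C)=O)C1(C)C | intermediate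
9 | dimethyl (2S*,4S*)-2-(hydroxymethyl)-3,3-dimethyl-4-(prop-1-en-2-yl)cyclopentane-1,1-dicarboxylate (racemic, not isolated) | C=C(C)[C@@H]1CC(C(=O)OC)(C(=O)OC)[C@@H](CO)C1(C)C | intermediate
10 | methyl (1R,5S,7S)-6,6-dimethyl-2-oxo-7-(prop-1-en-2-yl)-3-oxabicyclo[3.3.0]octane-1-carboxylate (cis-fused lactone ester, single enantiomer) | C=C(C)[C@@H]1C[C@@]2(C(=O)OC)C(=O)OC[C@H]2C1(C)C | intermediate
11 | lactol, methyl (5S,7S)-2-hydroxy-6,6-dimethyl-7-(prop-1-en-2-yl)-3-oxabicyclo[3.3.0]octane-1-carboxylate (ring fusion as in 10, anomer mixture) | C=C(C)[C@@H]1C[C@@]2(C(=O)OC)C(O)OC[C@H]2C1(C)C | intermediate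
12 | 1-(2-methyl-1,3-dioxolan-2-yl)ethenyllithium (not isolated) | [Li]C(=C)C1(C)OCCO1 | intermediate
13 | diol, methyl 1-[(1S)-1-hydroxy-2-(2-methyl-1,3-dioxolan-2-yl)prop-2-en-1-yl]-2-(hydroxymethyl)-3,3-dimethyl-4-(prop-1-en-2-yl)cyclopentane-1-carboxylate (C4 arm cis to CH2OH, ester trans, isopropenyl trans to CH2OH) | C=C(C)[C@@H]1C[C@@](C(=O)OC)([C@@H](O)C(=C)C2(C)OCCO2)[C@@H](CO)C1(C)C | intermediate
14 | bis(triethylsilyl) ether of 13 | C=C(C)[C@@H]1C[C@@](C(=O)OC)([C@@H](O[Si](CC)(CC)CC)C(=C)C2(C)OCCO2)[C@@H](CO[Si](CC)(CC)CC)C1(C)C | intermediate
15 | aldehyde, methyl 2-formyl-3,3-dimethyl-1-[(1S)-2-(2-methyl-1,3-dioxolan-2-yl)-1-(triethylsilyloxy)prop-2-en-1-yl]-4-(prop-1-en-2-yl)cyclopentane-1-carboxylate | C=C(C)[C@@H]1C[C@@](C(=O)OC)([C@@H](O[Si](CC)(CC)CC)C(=C)C2(C)OCCO2)[C@@H](C=O)C1(C)C | intermediate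
16 | 1-bromo-2-methylprop-1-ene | CC(C)=CBr | starting material
17 | 2-methylprop-1-enylmagnesium bromide (not isolated) | CC(C)=C[Mg]Br | intermediate
18 | allylic alcohol, C10 carbinol of 15 with 2-methylprop-1-enyl group (C10 epimers) | C=C(C)[C@@H]1C[C@@](C(=O)OC)([C@@H](O[Si](CC)(CC)CC)C(=C)C2(C)OCCO2)[C@@H](C(O)C=C(C)C)C1(C)C | intermediate
19 | enone ketal, methyl 3,3-dimethyl-2-(3-methylbut-2-enoyl)-1-[(1S)-2-(2-methyl-1,3-dioxolan-2-yl)-1-(triethylsilyloxy)prop-2-en-1-yl]-4-(prop-1-en-2-yl)cyclopentane-1-carboxylate | C=C(C)[C@@H]1C[C@@](C(=O)OC)([C@@H](O[Si](CC)(CC)CC)C(=C)C2(C)OCCO2)[C@@H](C(=O)C=C(C)C)C1(C)C | intermediate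
20 | enone methyl ketone, methyl 3,3-dimethyl-2-(3-methylbut-2-enoyl)-1-[(1S)-2-methylidene-3-oxo-1-(triethylsilyloxy)butyl]-4-(prop-1-en-2-yl)cyclopentane-1-carboxylate | C=C(C)[C@@H]1C[C@@](C(=O)OC)([C@@H](O[Si](CC)(CC)CC)C(=C)C(C)=O)[C@@H](C(=O)C=C(C)C)C1(C)C | intermediate
21 | siloxydiene–enone (precursor of the key step), methyl 3,3-dimethyl-2-(3-methylbut-2-enoyl)-1-[(1S)-2-methylidene-1,3-bis(triethylsilyloxy)but-3-en-1-yl]-4-(prop-1-en-2-yl)cyclopentane-1-carboxylate | C=C(C)[C@@H]1C[C@@](C(=O)OC)([C@@H](O[Si](CC)(CC)CC)C(=C)C(=C)O[Si](CC)(CC)CC)[C@@H](C(=O)C=C(C)C)C1(C)C | intermediate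
22 | bridged adduct (cyclopentane-fused bicyclo[4.3.1]dec-1(9)-ene; C9 silyl enol ether, C4 silyl ether, C10 ketone, C3 ester) | C=C(C)[C@@H]1C[C@@]2(C(=O)OC)[C@@H](O[Si](CC)(CC)CC)C3=C(O[Si](CC)(CC)CC)CC(C)(C)[C@@H](C3)C(=O)[C@H]2C1(C)C | intermediate
23 | C10 alcohol of 22 (C10 epimers) | C=C(C)[C@@H]1C[C@@]2(C(=O)OC)[C@@H](O[Si](CC)(CC)CC)C3=C(O[Si](CC)(CC)CC)CC(C)(C)[C@@H](C3)C(O)[C@H]2C1(C)C | intermediate
24 | C10 S-methyl xanthate of 23 | C=C(C)[C@@H]1C[C@@]2(C(=O)OC)[C@@H](O[Si](CC)(CC)CC)C3=C(O[Si](CC)(CC)CC)CC(C)(C)[C@@H](C3)C(OC(=S)SC)[C@H]2C1(C)C | intermediate
25 | C10-deoxy adduct | C=C(C)[C@@H]1C[C@@]2(C(=O)OC)[C@@H](O[Si](CC)(CC)CC)C3=C(O[Si](CC)(CC)CC)CC(C)(C)[C@@H](C3)C[C@H]2C1(C)C | intermediate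
26 | β-hydroxy ketone (C4–OH, C9=O, C5–H) | C=C(C)[C@@H]1C[C@@]2(C(=O)OC)[C@@H](O)[C@H]3C[C@@H](C[C@H]2C1(C)C)C(C)(C)CC3=O | intermediate
27 | bridged 1,3-diketone (C4=O, C9=O, C5–H) | C=C(C)[C@@H]1C[C@@]2(C(=O)OC)C(=O)[C@H]3C[C@@H](C[C@H]2C1(C)C)C(C)(C)CC3=O | intermediate
28 | geranyl acetate ((2E)-3,7-dimethylocta-2,6-dien-1-yl acetate) | CC(=O)OC/C=C(\C)CCC=C(C)C | starting material
29 | C5-geranyl diketo ester | C=C(C)[C@@H]1C[C@@]2(C(=O)OC)C(=O)[C@@]3(C/C=C(\C)CCC=C(C)C)C[C@@H](C[C@H]2C1(C)C)C(C)(C)CC3=O | intermediate
30 | des-benzoyl cage trione (C1–H) | C=C(C)[C@@H]1C[C@@]23C(=O)[C@@]4(C/C=C(\C)CCC=C(C)C)C[C@@H](C[C@H]2C1(C)C)C(C)(C)[C@H](C4=O)C3=O | intermediate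
31 | CNP0110731.1 | C=C(C)[C@@H]1C[C@@]23C(=O)[C@@]4(C/C=C(\C)CCC=C(C)C)C[C@@H](C[C@H]2C1(C)C)C(C)(C)[C@](C(=O)c1ccccc1)(C4=O)C3=O | target

## Step count and least certain steps

Total: 22 steps. Longest linear sequence: 20 steps (steps 3–22, from 5). Steps 1 and 2 are a two-step side branch that joins at step 7.

**Step 14 (key step).** The most likely failure is that the enol ether terminus C1 adds to the activated carbonyl carbon C10 (closing a seven-membered carbinol), or that the diene is protodesilylated, before the slow conjugate bond formation at the fully substituted C8 takes place. The two C4 epimers may also cyclise at different rates. Fallback: a base-mediated intramolecular double Michael addition that sets out from 20. LiN(SiMe3)2 in THF (−78 to 0 °C) would form the cross-conjugated dienolate of the methyl ketone, which adds through C1 to C8; the resulting C10 enolate then adds through C7 to C6, and Et3SiCl traps the C9 enolate. The sequence comes back to the route at 22 and makes no new isolated compound.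

**Step 21.** The condensation may be reversed: methoxide can reopen the strained, non-enolisable β-dicarbonyl product if the C1 anion does not form, and the neopentyl ester may be too unreactive at temperatures where this cleavage is still slow. Fallback: an aldol closure in place of the Claisen closure, setting out from 25, where the ester is the only carbonyl group. LiAlH4 would give the primary alcohol F1. HF·pyridine would give the keto diol F2, and Dess–Martin oxidation the keto aldehyde F3. Allylation with 28 as in step 20 would give the geranyl keto aldehyde F4. LiN(SiMe3)2 would close C1 onto the aldehyde to the cage hydroxy diketone F5, and Dess–Martin oxidation comes back to the route at 30.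

**Step 4.** The tertiary radical at C12 may be oxidised (to a lactone or an alkene) before it cyclises, and the cyclisation may show poor facial selectivity between the trans and cis arrangements of C11 and C13. Fallback: an iodine atom-transfer annulation, setting out from 7. NaH and N-iodosuccinimide would give the iodomalonate F6. Irradiation with (Bu3Sn)2 in the presence of 6 would give the cyclised tertiary iodide F7 under non-oxidising conditions, and dehydroiodination with DBU comes back to the route at 8.

**Step 13.** Enolisation may go toward the C10 enone (dienolate formation and epimerisation at C11), or the transient enolate may undergo conjugate reactions, in place of clean O-silylation of the methyl ketone enolate. Fallback: a change of order so that the diene is made while no second ketone is present, setting out from 18. Acetylation (Ac2O, DMAP, pyridine) would give the acetate F8, and ketal hydrolysis as in step 12 the methyl ketone acetate F9. Et3SiOTf with Et3N would give the siloxydiene acetate F10. i-Bu2AlH at −78 °C would remove the acetate to give the siloxydiene allylic alcohol F11, and MnO2 would oxidise it under neutral conditions, coming back to the route at 21.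

**Step 7.** Opening of the lithium lactolate may be slow, so that attack on the ester, or loss of the formyl carbon from the α-formyl ester by fragmentation, competes at the temperature required. Fallback: an open-chain aldehyde, setting out from 10. Me3Al and MeNH(OMe)·HCl would open the lactone to the hydroxy N-methoxy-N-methylamide F12. Et3SiCl with imidazole would give the silyl ether amide F13, and i-Bu2AlH at −78 °C the aldehyde F14. Addition of 12 at −78 °C would give the mono-silylated alcohol F15, and silylation as in step 8 comes back to the route at 14.

## Further compounds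

F0 | step 14 | none | none
F1 | step 21 | primary alcohol from reduction of the ester of 25 | C=C(C)[C@@H]1C[C@@]2(CO)[C@@H](O[Si](CC)(CC)CC)C3=C(O[Si](CC)(CC)CC)CC(C)(C)[C@@H](C3)C[C@H]2C1(C)C
F2 | step 21 | keto diol (C2–OH, C4–OH, C9=O) | C=C(C)[C@@H]1C[C@@]2(CO)[C@@H](O)[C@H]3C[C@@H](C[C@H]2C1(C)C)C(C)(C)CC3=O
F3 | step 21 | keto aldehyde (C2 aldehyde, C4=O, C9=O, C5–H) | C=C(C)[C@@H]1C[C@@]2(C=O)C(=O)[C@H]3C[C@@H](C[C@H]2C1(C)C)C(C)(C)CC3=O
F4 | step 21 | geranyl keto aldehyde | C=C(C)[C@@H]1C[C@@]2(C=O)C(=O)[C@@]3(C/C=C(\C)CCC=C(C)C)C[C@@H](C[C@H]2C1(C)C)C(C)(C)CC3=O
F5 | step 21 | cage hydroxy diketone (C2–OH, either epimer) | C=C(C)[C@@H]1C[C@@]23C(=O)[C@@]4(C/C=C(\C)CCC=C(C)C)C[C@@H](C[C@H]2C1(C)C)C(C)(C)[C@H](C4=O)C3O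
F6 | step 4 | dimethyl 2-iodo-2-(3-methylbut-2-en-1-yl)malonate | COC(=O)C(I)(CC=C(C)C)C(=O)OC
F7 | step 4 | dimethyl trans-2-(acetoxymethyl)-4-(2-iodopropan-2-yl)-3,3-dimethylcyclopentane-1,1-dicarboxylate (racemic) | CC(C)(I)[C@@H]1CC(C(=O)OC)(C(=O)OC)[C@@H](COC(C)=O)C1(C)C
F8 | step 13 | C10 acetate of 18 | C=C(C)[C@@H]1C[C@@](C(=O)OC)([C@@H](O[Si](CC)(CC)CC)C(=C)C2(C)OCCO2)[C@@H](C(OC(C)=O)C=C(C)C)C1(C)C
F9 | step 13 | methyl ketone acetate | C=C(C)[C@@H]1C[C@@](C(=O)OC)([C@@H](O[Si](CC)(CC)CC)C(=C)C(C)=O)[C@@H](C(OC(C)=O)C=C(C)C)C1(C)C
F10 | step 13 | siloxydiene acetate | C=C(C)[C@@H]1C[C@@](C(=O)OC)([C@@H](O[Si](CC)(CC)CC)C(=C)C(=C)O[Si](CC)(CC)CC)[C@@H](C(OC(C)=O)C=C(C)C)C1(C)C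
F11 | step 13 | siloxydiene allylic alcohol | C=C(C)[C@@H]1C[C@@](C(=O)OC)([C@@H](O[Si](CC)(CC)CC)C(=C)C(=C)O[Si](CC)(CC)CC)[C@@H](C(O)C=C(C)C)C1(C)C
F12 | step 7 | hydroxy N-methoxy-N-methylamide from 10 | C=C(C)[C@@H]1C[C@@](C(=O)OC)(C(=O)N(C)OC)[C@@H](CO)C1(C)C
F13 | step 7 | silyl ether amide | C=C(C)[C@@H]1C[C@@](C(=O)OC)(C(=O)N(C)OC)[C@@H](CO[Si](CC)(CC)CC)C1(C)C
F14 | step 7 | C4 aldehyde with C10 silyl ether | C=C(C)[C@@H]1C[C@@](C(=O)OC)(C=O)[C@@H](CO[Si](CC)(CC)CC)C1(C)C
F15 | step 7 | mono-silylated alcohol (C4–OH, C10–OSiEt3) | C=C(C)[C@@H]1C[C@@](C(=O)OC)([C@@H](O)C(=C)C2(C)OCCO2)[C@@H](CO[Si](CC)(CC)CC)C1(C)C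
A1 | alternative 1 | 3-diazo-2,4-dione with endo C7 prenyl group | CC(C)=CC[C@@H]1C[C@]2(C/C=C(\C)CCC=C(C)C)C(=O)C(=[N+]=[N-])C(=O)[C@@](C(=O)c3ccccc3)(C2=O)C1(C)C
A2 | alternative 1 | cyclopropane-fused homoadamantane trione | CC1(C)[C@@H]2C[C@@H]3C[C@]4(C/C=C(\C)CCC=C(C)C)C(=O)[C@]12C(=O)[C@@](C(=O)c1ccccc1)(C4=O)C3(C)C
A3 | alternative 2 | enol ether tethered to the cyclopentane-1,1-dicarbonyl dichloride | C=C(C)[C@@H]1CC(C(Cl)=O)(C(Cl)=O)[C@@H](C[C@@H]2CC(C/C=C(\C)CCC=C(C)C)=C(OC)CC2(C)C)C1(C)C
A4 | alternative 2 | des-benzoyl cage trione (C1–H), identical with 30 | C=C(C)[C@@H]1C[C@@]23C(=O)[C@@]4(C/C=C(\C)CCC=C(C)C)C[C@@H](C[C@H]2C1(C)C)C(C)(C)[C@H](C4=O)C3=O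
A5 | alternative 3 | C7-formyl trione with 2-methylprop-1-enyl and prenyl groups on C3 | O=C[C@@H]1C[C@]2(C/C=C(\C)CCC=C(C)C)C(=O)[C@@](C=C(C)C)(CC=C(C)C)C(=O)[C@@](C(=O)c3ccccc3)(C2=O)C1(C)C
A6 | alternative 3 | C10-hydroxy target | C=C(C)[C@@H]1C[C@@]23C(=O)[C@@]4(C/C=C(\C)CCC=C(C)C)C[C@@H]([C@@H](O)[C@H]2C1(C)C)C(C)(C)[C@](C(=O)c1ccccc1)(C4=O)C3=O
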